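**Retrosynthetic overview** (labdane numbering is used for all decalin compounds)

1. The target is the 6α-angelate of (12E)-labda-12,14-diene-6α,8α-diol (5S,6S,8R,9R,10S). The ester goes on last, and the diene is grown late (cross-metathesis, Wittig) from a C9 allyl group.
2. The C6–O/C8–O pair of ring B is traced back to a 7α,8α-epoxy-6-ketone and from there to the Δ7-6-ketone 17.
3. Key disconnection: C5–C10 and C7–C8 are cut together. The enabling feature is in ring B: the C6 carbonyl carbon sits between C5 and C7 (an acetone-type 1,3-bis-nucleophile), and C10–C9–C8 is an enone (C10 the β-carbon, C8 the carbonyl). Ring B is their [3+3] Michael/aldol union, and the C1–C3 chain with the C4 gem-dimethyl group ties C5 to C10 as ring A. The precursor is the open-chain, achiral keto-enone 11.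
4. Ring order: ring A first (C5→C10 Michael), ring B second (C7→C8 aldol, then dehydration), both in one flask. C10 is set by the catalyst, C5 by equilibration, C9 by kinetic γ-protonation (step 7), C8 by α-face epoxidation, C6 by dissolving-metal reduction.
5. Compound 11 comes from mesityl oxide plus allylsilane (Hosomi–Sakurai) and from acetylacetone (allylation, enol triflate), joined by a B-alkyl Suzuki coupling.

Key step: step 6

Assumption: which antipode of the chiral acid in step 6 gives the 10S series cannot be assigned on paper, so both antipodes (available from (R)- and (S)-BINOL) are tested and the one giving 10S is used.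

Step 1
Reactants: 1 acetylacetone (pentane-2,4-dione); 2 allyl bromide
Product: 3 3-allylpentane-2,4-dione
Conditions: K2CO3, acetone, reflux (1 in slight excess)
Reagents that add atoms: none
Why: C-alkylation of the stabilised 1,3-diketone enolate with an allylic halide is a standard monoalkylation, and the excess of diketone should suppress diallylation.

Step 2
Reactants: 3 3-allylpentane-2,4-dione
Product: 4 (Z)-4-oxo-3-(prop-2-en-1-yl)pent-2-en-2-yl trifluoromethanesulfonate
Conditions: Tf2O, i-Pr2NEt, CH2Cl2, −78 → 0 °C
Reagents that add atoms: trifluoromethanesulfonic anhydride, O=S(=O)(OS(=O)(=O)C(F)(F)F)C(F)(F)F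
Why: O-sulfonylation of the enol of a symmetrical 1,3-diketone (enol triflate formation) has no regiochemical issue, and the internally hydrogen-bonded enol should give the Z isomer.

Step 3
Reactants: 5 mesityl oxide; 6 allyltrimethylsilane
Product: 7 4,4-dimethylhept-6-en-2-one
Conditions: TiCl4, CH2Cl2, −78 °C; H2O
Reagents that add atoms: none
Why: Hosomi–Sakurai conjugate allylation of a β,β-disubstituted enone builds the quaternary gem-dimethyl carbon (the later C4) and the three-carbon chain (C1–C3) in one step.

Step 4
Reactants: 7 4,4-dimethylhept-6-en-2-one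
Product: 8 2-(2,2-dimethylpent-4-en-1-yl)-2-methyl-1,3-dioxolane
Conditions: ethylene glycol, p-TsOH (cat.), benzene, reflux, Dean–Stark
Reagents that add atoms: ethylene glycol, OCCO
Why: Ketalisation masks the methyl ketone, which would otherwise compete with the alkene for 9-BBN in step 5.

Step 5
Reactants: 8 2-(2,2-dimethylpent-4-en-1-yl)-2-methyl-1,3-dioxolane; 4 (Z)-enol triflate
Product: 11 (Z)-4,8,8-trimethyl-3-(prop-2-en-1-yl)undec-3-ene-2,10-dione, via alkylborane 9 (not isolated), via coupled dioxolane 10 (not isolated)
Conditions: 9-BBN (1.0 equiv to 8), THF, 0 °C → rt; then 4 (0.9 equiv), Pd(dppf)Cl2 (5 mol%), AsPh3, aq. K3PO4, DMF/THF, rt; crude product, then PPTS (cat.), acetone/H2O, 50 °C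
Reagents that add atoms: water, O
Why: B-alkyl Suzuki–Miyaura coupling of a primary alkyl-9-BBN (anti-Markovnikov hydroboration of the terminal alkene, complete before 4 is added so that its allyl group is not touched) with an activated enol triflate proceeds with retention of alkene geometry, and mild acid then frees the methyl ketone.

Step 6
Reactants: 11 (Z)-4,8,8-trimethyl-3-(prop-2-en-1-yl)undec-3-ene-2,10-dione
Product: 14 trans-fused enone 14,15,16-trinorlabda-7,12-dien-6-one (5α-H; 10β-methyl; C9 epimers), via Michael adduct 12 (not isolated), via ketol 13 (not isolated)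
Conditions: confined chiral Brønsted acid of the BINOL-derived imidodiphosphorimidate (IDPi) type (5 mol%), 5 Å MS, toluene (0.05 M), 50 °C
Reagents that add atoms: none
Why: Proposed new method: the strong confined chiral acid protonates the enone carbonyl of 11, placing positive charge on tertiary C10, while the saturated methyl ketone enolises toward its more substituted α-carbon C5; this enol closes ring A by a 6-(enolexo)-exo-trig Michael addition (C5–C10, helped by the gem-dimethyl effect of C4), the C8 ketone is restored by tautomerisation, the C6 ketone re-enolises toward C7 and closes ring B by a 6-(enolendo)-exo-trig aldol addition (C7–C8), and loss of water from ketol 13 makes the sequence irreversible. The closest known reaction type is the acid-catalysed Robinson-type Michael/aldol condensation, known with chiral phosphoric acids for β-keto ester enols, together with the activation of simple enones and divinyl ketones by imidodiphosphorimidate acids; what has not been shown is a simple ketone enol adding to a tetrasubstituted acyclic enone in this topology, where the aldol acceptor is the carbonyl of the Michael acceptor itself. The quaternary centre C10 is set by the catalyst, whose chiral counter-anion pocket must differentiate the two faces of the planar C10 cation; C5 is epimerisable α to the C6 carbonyl and should settle as the trans-fused 5α-H isomer; the C8 carbinol of 13 disappears on dehydration, and C9 is left as a mixture on purpose because step 7 resets it. The step needs regioselection among two nucleophilic α-carbons and two carbonyl acceptors, and ring size secures it: only C5→C10 gives a six-membered ring (C7→C10 and C5→C8 would give eight-membered rings, C7→C8 before ring A a ten-membered ring), and only once ring A exists can C7 reach C8 through a six-membered ring. The allyl group should be safe because its alkene can reach the cationic C10 or C8 only through four-membered or 5-endo closures.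

Step 7
Reactants: 14 trans-fused enone (C9 epimers)
Product: 17 14,15,16-trinorlabda-7,12-dien-6-one (5α-H; 9α-H; 10β-methyl), via potassium dienolate 15 (not isolated), via deconjugated Δ8 ketone 16 (not isolated)
Conditions: KOt-Bu (3 equiv), t-BuOH/THF, rt; inverse quench into 10% aq. AcOH, 0 °C; then DBU (0.1 equiv), CH2Cl2, 0 °C → rt, stopped at full reconjugation
Reagents that add atoms: none
Why: Enone deconjugation–reconjugation through the extended enolate: thermodynamic deprotonation gives the through-conjugated dienolate 15 with planar C9, kinetic protonation at C7 gives the Δ8 ketone 16, and base-catalysed reconjugation protonates C9 axially from the α-face, anti to the axial C10 methyl group, which sets 9α-H with the allyl group β (C5 stays trans-fused because the α-face is both the kinetic and the thermodynamic side for its reprotonation).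

Step 8
Reactants: 17 Δ7-6-ketone (9α-H)
Product: 18 7α,8α-epoxy-14,15,16-trinorlabd-12-en-6-one
Conditions: 30% H2O2, aq. NaOH (cat.), MeOH, 0 °C → rt
Reagents that add atoms: hydrogen peroxide, OO
Why: Weitz–Scheffer nucleophilic epoxidation: hydroperoxide adds to C8 from the α-face because the β-face is covered by the axial C10 methyl and the β-allyl group at C9, and closure on the same face gives the 7α,8α-epoxide, which fixes C8 with oxygen α and methyl β.

Step 9
Reactants: 18 7α,8α-epoxy ketone
Product: 20 14,15,16-trinorlabd-12-ene-6α,8α-diol, via hydroxy ketone 19 (not isolated)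
Conditions: Li (excess), NH3(l)/THF, −78 °C; then EtOH, −78 → −33 °C; NH4Cl
Reagents that add atoms: none
Why: Dissolving-metal reduction: the ketyl cleaves the Cα–O bond (C7–O) to the enolate of β-hydroxy ketone 19 with the C8–O bond and configuration untouched, and after protonation by ethanol the ketone is reduced further under thermodynamic control to the equatorial 6α-alcohol (a 6β-hydroxyl would be 1,3-diaxial to the C4β and C10 methyl groups), the isolated terminal alkene being inert.

Step 10
Reactants: 20 14,15,16-trinorlabd-12-ene-6α,8α-diol; 21 methacrolein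
Product: 22 (12E)-6α,8α-dihydroxy-15-norlabd-12-en-14-al
Conditions: Hoveyda–Grubbs second-generation catalyst (5 mol%), 21 (10 equiv), CH2Cl2, 40 °C
Reagents that add atoms: none
Why: Olefin cross-metathesis of a terminal alkene with a 1,1-disubstituted enal should give the trisubstituted (E)-enal (aldehyde trans to C11) and tolerates the free hydroxyl groups.

Step 11
Reactants: 22 (12E)-enal
Product: 23 (12E)-labda-12,14-diene-6α,8α-diol
Conditions: Ph3PCH3Br, KHMDS (excess), THF, 0 °C; then 22, −78 → 0 °C
Reagents that add atoms: methyltriphenylphosphonium bromide, C[P+](c1ccccc1)(c1ccccc1)c1ccccc1.[Br-]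
Why: Wittig methylenation of the enal completes the 12E,14-diene without touching the C12=C13 geometry.

Step 12
Reactants: 23 (12E)-labda-12,14-diene-6α,8α-diol; 24 angelic acid ((Z)-2-methylbut-2-enoic acid)
Product: 26 (12E)-8α-hydroxylabda-12,14-dien-6α-yl (Z)-2-methylbut-2-enoate, via mixed anhydride 25 (not isolated)
Conditions: 24, 2,4,6-trichlorobenzoyl chloride, Et3N, toluene, rt; then 23, 80 °C (no DMAP)
Reagents that add atoms: none
Why: Yamaguchi-type mixed-anhydride esterification without a nucleophilic catalyst avoids the addition–elimination pathway that turns angelates into tiglates; the alcohol attacks the less hindered angeloyl carbonyl, and only the secondary equatorial 6α-hydroxyl reacts while the tertiary 8α-hydroxyl stays free.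

**Compound list**

1 | acetylacetone (pentane-2,4-dione) | CC(=O)CC(C)=O | starting material
2 | allyl bromide | C=CCBr | starting material
3 | 3-allylpentane-2,4-dione | CC(=O)C(CC=C)C(C)=O | intermediate
4 | (Z)-4-oxo-3-(prop-2-en-1-yl)pent-2-en-2-yl trifluoromethanesulfonate | C/C(OS(=O)(=O)C(F)(F)F)=C(\CC=C)C(C)=O | intermediate
5 | mesityl oxide (4-methylpent-3-en-2-one) | CC(=O)C=C(C)C | starting material
6 | allyltrimethylsilane | C=CC[Si](C)(C)C | starting material
7 | 4,4-dimethylhept-6-en-2-one | CC(=O)CC(C)(C)CC=C | intermediate
8 | 2-(2,2-dimethylpent-4-en-1-yl)-2-methyl-1,3-dioxolane | CC1(CC(C)(C)CC=C)OCCO1 | intermediate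
9 | 9-[4,4-dimethyl-5-(2-methyl-1,3-dioxolan-2-yl)pentyl]-9-borabicyclo[3.3.1]nonane | CC1(CC(C)(C)CCCB2C3CCCC2CCC3)OCCO1 | intermediate
10 | (Z)-4,8,8-trimethyl-9-(2-methyl-1,3-dioxolan-2-yl)-3-(prop-2-en-1-yl)non-3-en-2-one | CC1(CC(C)(C)CCC/C(C)=C(/CC=C)C(C)=O)OCCO1 | intermediate
11 | (Z)-4,8,8-trimethyl-3-(prop-2-en-1-yl)undec-3-ene-2,10-dione (open-chain keto-enone, achiral) | CC(=O)CC(C)(C)CCC/C(C)=C(/CC=C)C(C)=O | intermediate
12 | Michael adduct, 3-(2-acetyl-1,3,3-trimethylcyclohexyl)hex-5-en-2-one; ring acetyl cis to the ring methyl (5α-H, 10β-methyl); C9 epimers | C=CCC(C(C)=O)[C@@]1(C)CCCC(C)(C)[C@@H]1C(C)=O | intermediate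
13 | ketol, 8-hydroxy-14,15,16-trinorlabd-12-en-6-one (5α-H, 10β-methyl; C8 and C9 epimers) | C=CCC1[C@@]2(C)CCCC(C)(C)[C@@H]2C(=O)CC1(C)O | intermediate
14 | 14,15,16-trinorlabda-7,12-dien-6-one (5α-H, 10β-methyl; C9 epimers) | C=CCC1[C@@]2(C)CCCC(C)(C)[C@@H]2C(=O)C=C1C | intermediate
15 | potassium 14,15,16-trinorlabda-6,8,12-trien-6-olate (through-conjugated dienolate) | C=CCC1=C(C)C=C([O-])[C@H]2C(C)(C)CCC[C@]12C.[K+] | intermediate
16 | 14,15,16-trinorlabda-8,12-dien-6-one (5α-H, 10β-methyl) | C=CCC1=C(C)CC(=O)[C@H]2C(C)(C)CCC[C@]12C | intermediate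
17 | 14,15,16-trinorlabda-7,12-dien-6-one (5α-H, 9α-H, 10β-methyl) | C=CC[C@@H]1[C@@]2(C)CCCC(C)(C)[C@@H]2C(=O)C=C1C | intermediate
18 | 7α,8α-epoxy-14,15,16-trinorlabd-12-en-6-one | C=CC[C@@H]1[C@@]2(C)CCCC(C)(C)[C@@H]2C(=O)[C@H]3O[C@@]13C | intermediate
19 | 8α-hydroxy-14,15,16-trinorlabd-12-en-6-one | C=CC[C@@H]1[C@@]2(C)CCCC(C)(C)[C@@H]2C(=O)C[C@@]1(C)O | intermediate
20 | 14,15,16-trinorlabd-12-ene-6α,8α-diol | C=CC[C@@H]1[C@@]2(C)CCCC(C)(C)[C@@H]2[C@@H](O)C[C@@]1(C)O | intermediate
21 | methacrolein | C=C(C)C=O | starting material
22 | (12E)-6α,8α-dihydroxy-15-norlabd-12-en-14-al | O=C/C(C)=C/C[C@@H]1[C@@]2(C)CCCC(C)(C)[C@@H]2[C@@H](O)C[C@@]1(C)O | intermediate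
23 | (12E)-labda-12,14-diene-6α,8α-diol | C=C/C(C)=C/C[C@@H]1[C@@]2(C)CCCC(C)(C)[C@@H]2[C@@H](O)C[C@@]1(C)O | intermediate
24 | angelic acid ((Z)-2-methylbut-2-enoic acid) | C/C=C(/C)C(=O)O | starting material
25 | angelic 2,4,6-trichlorobenzoic anhydride | C/C=C(/C)C(=O)OC(=O)c1c(Cl)cc(Cl)cc1Cl | intermediate
26 | (5S,6S,8R,9R,10S,12E)-8-hydroxylabda-12,14-dien-6-yl (Z)-2-methylbut-2-enoate (CNP0582767.1) | C=C/C(C)=C/C[C@@H]1[C@@]2(C)CCCC(C)(C)[C@@H]2[C@@H](OC(=O)/C(C)=C\C)C[C@@]1(C)O | target

**Step count and risks**

Total steps: 12. Longest linear sequence: 10 (steps 3, 4, 5, 6, 7, 8, 9, 10, 11, 12; the branch through steps 1 and 2 is equally long).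

Steps most likely to fail:

1. Step 6 (Proposed new method). What may go wrong: the twisted, tetrasubstituted enone may not be electrophilic enough for the hindered C5–C10 closure, the Michael event may revert before the aldol closure, or the catalyst may discriminate the two faces of C10 poorly. Fallback with known chemistry, setting out from 11: p-TsOH·H2O (0.2 equiv), toluene, reflux, Dean–Stark. This is the classical acid-mediated Robinson-type Michael/aldol condensation. It passes through the racemic Michael adduct (12 with its enantiomer ent-12 F1) and the racemic ketol (13 with its enantiomer ent-13 F2) to the racemic enone (14 with its enantiomer ent-14 F3). The step 7 protocol then runs through the racemic dienolate (15 with its enantiomer ent-15 F4) and the racemic Δ8 ketone (16 with its enantiomer ent-16 F5) to racemic 17 (17 with its enantiomer ent-17 F6). This is resolved by preparative chromatography on a chiral stationary phase (SFC), and the route is rejoined at 17.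

2. Step 9. What may go wrong: retro-aldol opening of ring B at the β-alkoxy ketone stage before the second reduction, or incomplete thermodynamic control at C6. Fallback, setting out from 18: SmI2 (2.5 equiv), THF/MeOH, −90 °C opens the epoxide under near-neutral conditions to ketol 19, which is isolated. NaBH4, MeOH, 0 °C then reduces it from the open α-face to the axial alcohol 14,15,16-trinorlabd-12-ene-6β,8α-diol F7. Hydrogen-transfer epimerisation with Shvo's catalyst (2 mol%, toluene, 90 °C) equilibrates C6 to the strongly favoured equatorial 6α-alcohol, and the route is rejoined at 20.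

3. Step 12. What may go wrong: Z→E isomerisation of the angeloyl unit to the tiglate during activation or heating, or sluggish acylation of the hindered 6α-hydroxyl. Fallback, setting out from 23: 2-[bis(2,2,2-trifluoroethoxy)phosphoryl]propanoic acid, DIC, DMAP, CH2Cl2 gives the 6-O-phosphonopropionate of 23 F8. KHMDS (1.05 equiv), 18-crown-6, THF, −78 °C, then acetaldehyde (Still–Gennari olefination) builds the (Z)-2-methylbut-2-enoate on the ester, and the route is rejoined at 26.

Further compounds
F1 | step 6 | ent-12, enantiomer of Michael adduct 12 (C9 epimers) | C=CCC(C(C)=O)[C@]1(C)CCCC(C)(C)[C@H]1C(C)=O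
F2 | step 6 | ent-13, enantiomer of ketol 13 (C8 and C9 epimers) | C=CCC1[C@]2(C)CCCC(C)(C)[C@H]2C(=O)CC1(C)O
F3 | step 6 | ent-14, enantiomer of enone 14 (C9 epimers) | C=CCC1[C@]2(C)CCCC(C)(C)[C@H]2C(=O)C=C1C
F4 | step 6 | ent-15, enantiomer of potassium dienolate 15 | C=CCC1=C(C)C=C([O-])[C@@H]2C(C)(C)CCC[C@@]12C.[K+]
F5 | step 6 | ent-16, enantiomer of Δ8 ketone 16 | C=CCC1=C(C)CC(=O)[C@@H]2C(C)(C)CCC[C@@]12C
F6 | step 6 | ent-17, enantiomer of enone 17 | C=CC[C@H]1[C@]2(C)CCCC(C)(C)[C@H]2C(=O)C=C1C
F7 | step 9 | 14,15,16-trinorlabd-12-ene-6β,8α-diol | C=CC[C@@H]1[C@@]2(C)CCCC(C)(C)[C@@H]2[C@H](O)C[C@@]1(C)O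
F8 | step 12 | (12E)-8α-hydroxylabda-12,14-dien-6α-yl 2-[bis(2,2,2-trifluoroethoxy)phosphoryl]propanoate | C=C/C(C)=C/C[C@@H]1[C@@]2(C)CCCC(C)(C)[C@@H]2[C@@H](OC(=O)C(C)P(=O)(OCC(F)(F)F)OCC(F)(F)F)C[C@@]1(C)O
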